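**Plan**

1. Locants follow the bicyclo[3.3.1]nonane core: C1 (benzoyl), C2/C4 (ketones flanking C3), C5 (geranyl), C6, C7, C8 (CMe2), C9 (bridging ketone). Retrosynthesis first contracts the 1,2-dioxepane: its O–CH bond is cut and the peroxy oxygen is returned to the C4 ketone, giving a six-membered 1,2-dioxan-3-ol (peroxy-hemiketal) and a free C3 prenyl group.
2. Next the C3–CH bond of the homoadamantane and the C(CH3)2–OO bond are cut (radical/O2 cascade) to a 7-endo-prenyl bicyclo[3.3.1]nonane-2,4,9-trione. Its C7 chain is cut back to an aldehyde stored as an adamantanol. The bonds C5–C6, C1–C8 and C3–CH(OH) are cut together to a benzoylphloroglucinol and an acetoxymethyl enal, and last the two aryl–allyl bonds.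
3. Forward ring order: benzene ring → adamantane cage (one step) → retro-aldol opening to the bicyclo[3.3.1] core → homoadamantane plus 1,2-dioxane (one step) → one-atom ring expansion to the 1,2-dioxepane.
4. Enabling feature: the C4 carbonyl of the cyclohexane-1,3,5-trione ring lies 1,3 to the tertiary peroxy carbon across the new C3–CH bond, so the hydroperoxide rests as a six-membered hemiketal. The rigid cage holds that peroxide gauche to the C3–CH2 of the prenyl group, whose CH terminus is five atoms from the peroxy oxygen (7-exo).
5. Stereochemistry: C5 from a chiral phase-transfer catalyst; C1 and C7 relayed from it in the annulation (aldol capture of the endo aldehyde); C3 and the homoadamantane CH by the cage in the radical cyclisation; the peroxy-bearing CH by the cage in the key step.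

Key step: step 12

Remark: the cinchonidine-derived catalyst is assumed to be the pseudoenantiomer that delivers the drawn antipode (otherwise the cinchonine-derived salt is taken).

**Route**

Step 1
Reactants: 1 diethyl 2-(propan-2-ylidene)propanedioate
Product: 2 2-(propan-2-ylidene)propane-1,3-diol
Conditions: i-Bu2AlH (4.5 equiv), CH2Cl2, −78 → 0 °C; aq. potassium sodium tartrate
Reagents that add atoms: none
Why: Exhaustive 1,2-reduction of both esters of an alkylidene malonate by i-Bu2AlH should give the allylic diol without conjugate reduction (ester reduction).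

Step 2
Reactants: 2 2-(propan-2-ylidene)propane-1,3-diol
Product: 3 2-(hydroxymethyl)-3-methylbut-2-enal
Conditions: MnO2 (activated, 10 equiv), CH2Cl2, 23 °C
Reagents that add atoms: none
Why: Allylic oxidation with MnO2 should stop after one hydroxymethyl group, because the enal formed makes the alkene electron-poor and the second allylic alcohol much less reactive.

Step 3
Reactants: 3 2-(hydroxymethyl)-3-methylbut-2-enal
Product: 4 (2-formyl-3-methylbut-2-en-1-yl) acetate
Conditions: Ac2O, pyridine, DMAP (cat.), CH2Cl2, 0 °C
Reagents that add atoms: acetic anhydride, CC(=O)OC(C)=O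
Why: O-Acetylation turns the allylic hydroxyl into the leaving group needed for the later C-alkylation.

Step 4
Reactants: 5 (2,4,6-trihydroxyphenyl)(phenyl)methanone; 6 1-bromo-3-methylbut-2-ene
Product: 7 3-prenyl-2,4,6-trihydroxybenzophenone
Conditions: KOH (10 % aq.), 0 °C
Reagents that add atoms: none
Why: Alkylation of the phloroglucinol-type phenoxide with an allylic bromide in water favours carbon over oxygen, and one of the two equivalent free ring positions reacts (C-prenylation).

Step 5
Reactants: 7 3-prenyl-2,4,6-trihydroxybenzophenone; 8 geranyl bromide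
Product: 9 3-geranyl-5-prenyl-2,4,6-trihydroxybenzophenone
Conditions: KOH (10 % aq.), 0 → 23 °C
Reagents that add atoms: none
Why: The second C-alkylation can only take the one remaining ring C–H, and the SN2 displacement keeps the E geometry of the geranyl unit.

Step 6
Reactants: 9 3-geranyl-5-prenyl-2,4,6-trihydroxybenzophenone; 4 (2-formyl-3-methylbut-2-en-1-yl) acetate
Product: 11 adamantanol, via dearomatised enal 10 (not isolated)
Conditions: O-allyl-N-(9-anthracenylmethyl)cinchonidinium bromide (20 mol %), CsOH·H2O, CH2Cl2, 4 Å molecular sieves, −50 → −20 °C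
Reagents that add atoms: none
Why: Alkylative dearomatisation–annulation: within the chiral ammonium ion pair the geranyl-bearing ring carbon is alkylated by the allylic acetate (SN2, sets the C5 quaternary centre), the benzoyl-bearing carbon then adds to the β,β-dimethyl enal (Michael addition, C1–C8 bond) and the prenyl-bearing enol carbon closes on the aldehyde (aldol), which fixes C1 and C7 relative to C5 and stores the aldehyde on the endo face, although alkylation at the equally nucleophilic prenyl-bearing carbon gives a constitutional isomer that has to be separated.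

Step 7
Reactants: 11 adamantanol
Product: 12 7-endo-(1-hydroxyallyl) bicyclic enol
Conditions: CeCl3, CH2=CHMgBr (excess), THF, −78 → −30 °C
Reagents that add atoms: vinylmagnesium bromide, C=C[Mg]Br
Why: The alkoxide of 11 undergoes retro-aldol cleavage and the weakly basic vinylcerium reagent adds to the endo aldehyde as it is released, before C7 can epimerise (retro-aldol/organocerium 1,2-addition), so the endo side chain is kept and both carbinol epimers serve.

Step 8
Reactants: 12 7-endo-(1-hydroxyallyl) bicyclic enol
Product: 13 allylic acetate enol acetate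
Conditions: Ac2O, Et3N, DMAP (cat.), CH2Cl2, 0 → 23 °C
Reagents that add atoms: acetic anhydride, CC(=O)OC(C)=O
Why: Acetylation activates the secondary allylic alcohol for ionisation and masks the enol at the same time (the regioisomeric enol acetate would serve equally).

Step 9
Reactants: 13 allylic acetate enol acetate
Product: 14 7-endo-allyl bicyclic enol
Conditions: Pd(PPh3)4 (5 mol %), HCO2NH4, 1,4-dioxane, 90 °C; then K2CO3 (cat.), MeOH, 23 °C
Reagents that add atoms: none
Why: Tsuji reduction: zerovalent palladium ionises the allylic acetate and formate delivers hydride to the more substituted terminus of the allyl complex to give the terminal alkene, and carbonate-catalysed methanolysis then frees the enol.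

Step 10
Reactants: 14 7-endo-allyl bicyclic enol
Product: 15 7-endo-prenyl bicyclic enol
Conditions: second-generation Grubbs catalyst (H2IMes)(PCy3)Cl2Ru=CHPh (5 mol %), 2-methylbut-2-ene (excess), CH2Cl2, 40 °C
Reagents that add atoms: 2-methylbut-2-ene, CC=C(C)C
Why: Cross-metathesis converts only the terminal allyl group into prenyl, since the trisubstituted prenyl and geranyl alkenes do not enter the catalytic cycle.

Step 11
Reactants: 15 7-endo-prenyl bicyclic enol
Product: 16 homoadamantane 1,2-dioxan-3-ol
Conditions: Mn(OAc)3·2H2O (20 mol %), O2 (5 atm), AcOH, 23 °C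
Reagents that add atoms: dioxygen, O=O
Why: Aerobic oxidative radical cyclisation of a 2-alkyl-1,3-diketone catalysed by trivalent manganese, the intramolecular form of the known 1,2-dioxan-3-ol synthesis: the C3 radical closes 7-exo-trig on the endo prenyl group, which reaches it from one face only and turns its C(CH3)2 end away from the C8 methyl groups (sets C3 and the adjacent CH), the tertiary radical takes up O2, divalent manganese reduces the peroxyl radical, and the hydroperoxide adds to the neighbouring C4 ketone in the only configuration the ring fusion allows.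

Step 12
Reactants: 16 homoadamantane 1,2-dioxan-3-ol
Product: 18 target, via dioxepane hydroperoxide 17 (not isolated)
Conditions: t-BuON=NOt-Bu (20 mol %), O2 (1 atm), C6H6 (0.01 M), 35 °C; then PPh3, 0 °C
Reagents that add atoms: dioxygen, O=O
Why: Proposed new method: tert-butoxyl radicals from the hyponitrite start a chain in which the hemiketal (through its hydroperoxy-ketone tautomer, or by O–H abstraction and loss of the C4 carbonyl from the alkoxyl radical) gives the tertiary peroxyl radical, which adds 7-exo-trig to the CH terminus of the C3 prenyl group; the 2-propyl radical takes up O2 and the new peroxyl radical abstracts hydrogen from the next hemiketal molecule, so the six-membered 1,2-dioxan-3-ol is enlarged by one ring atom to the 1,2-dioxepane while C4 returns to the ketone, and PPh3 then reduces only the side-chain hydroperoxide. The closest known reactions are the hyponitrite/O2 peroxyl-radical cyclisations of unsaturated hydroperoxides to 1,2-dioxolanes and 1,2-dioxanes and the thiol–olefin co-oxygenation; neither a cyclic peroxy-hemiketal as the hydroperoxide reservoir nor the 7-exo closure has been shown. One ring is closed, the dioxepane, in the 7-exo-trig radical mode, and the 1,2-dioxane is opened in the same event. The new stereocentre, the peroxy-bearing CH, is set by substrate control: the cage holds the peroxy carbon gauche to the C3 methylene, and addition is expected on the alkene face that leaves the bulky C(CH3)2 radical terminus pseudo-equatorial and outside the cage, which is the configuration of the target. The step needs the 7-exo closure to outrun intermolecular hydrogen abstraction by the first peroxyl radical (dilution, no metal reductant), selectivity over the two geranyl alkenes (too remote for a small-ring closure) and survival of the O–O bond (neutral medium, 35 °C, phosphine reduces ROOH but not ROOR).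

**Compound list**

1 | diethyl 2-(propan-2-ylidene)propanedioate | CCOC(=O)C(C(=O)OCC)=C(C)C | starting material
2 | 2-(propan-2-ylidene)propane-1,3-diol | OCC(CO)=C(C)C | intermediate
3 | 2-(hydroxymethyl)-3-methylbut-2-enal | O=CC(CO)=C(C)C | intermediate
4 | (2-formyl-3-methylbut-2-en-1-yl) acetate | CC(=O)OCC(C=O)=C(C)C | intermediate
5 | (2,4,6-trihydroxyphenyl)(phenyl)methanone | O=C(c1ccccc1)c1c(O)cc(O)cc1O | starting material
6 | 1-bromo-3-methylbut-2-ene (prenyl bromide) | CC(C)=CCBr | starting material
7 | [2,4,6-trihydroxy-3-(3-methylbut-2-en-1-yl)phenyl](phenyl)methanone | O=C(c1ccccc1)c1c(O)cc(O)c(CC=C(C)C)c1O | intermediate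
8 | (2E)-1-bromo-3,7-dimethylocta-2,6-diene (geranyl bromide) | CC(C)=CCC/C(C)=C/CBr | starting material
9 | {3-[(2E)-3,7-dimethylocta-2,6-dien-1-yl]-2,4,6-trihydroxy-5-(3-methylbut-2-en-1-yl)phenyl}(phenyl)methanone | O=C(c1ccccc1)c1c(O)c(C/C=C(\C)CCC=C(C)C)c(O)c(CC=C(C)C)c1O | intermediate
10 | dearomatised enal: 2-benzoyl-6-geranyl-6-(2-formyl-3-methylbut-2-enyl)-3,5-dihydroxy-4-prenylcyclohexa-2,4-dien-1-one, quaternary carbon as drawn (not isolated) | CC(C)=CCC/C(C)=C/C[C@@]1(CC(C=O)=C(C)C)C(=O)C(C(=O)c2ccccc2)=C(O)C(CC=C(C)C)=C1O | intermediate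
11 | adamantanol: 1-benzoyl-5-geranyl-8,8-dimethyl-3-prenyl adamantane-2,4,9-trione cage with a CH(OH) bridge between C3 and C7; bridgeheads as drawn, mixture of carbinol epimers | CC(C)=CCC/C(C)=C/C[C@]12C[C@@H]3C(O)[C@](CC=C(C)C)(C1=O)C(=O)[C@](C(=O)c4ccccc4)(C2=O)C3(C)C | intermediate
12 | 1-benzoyl-5-geranyl-4-hydroxy-7-endo-(1-hydroxyprop-2-enyl)-8,8-dimethyl-3-prenylbicyclo[3.3.1]non-3-ene-2,9-dione, mixture of carbinol epimers | CC(C)=CCC/C(C)=C/C[C@]12C[C@H](C(O)C=C)C(C)(C)[C@@](C(=O)c3ccccc3)(C2=O)C(=O)C(CC=C(C)C)=C1O | intermediate
13 | allylic acetate and C4 enol acetate of 12 | CC(C)=CCC/C(C)=C/C[C@]12C[C@H](C(OC(C)=O)C=C)C(C)(C)[C@@](C(=O)c3ccccc3)(C2=O)C(=O)C(CC=C(C)C)=C1OC(C)=O | intermediate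
14 | 7-endo-allyl-1-benzoyl-5-geranyl-4-hydroxy-8,8-dimethyl-3-prenylbicyclo[3.3.1]non-3-ene-2,9-dione | CC(C)=CCC/C(C)=C/C[C@]12C[C@H](CC=C)C(C)(C)[C@@](C(=O)c3ccccc3)(C2=O)C(=O)C(CC=C(C)C)=C1O | intermediate
15 | 1-benzoyl-5-geranyl-4-hydroxy-8,8-dimethyl-3,7-endo-diprenylbicyclo[3.3.1]non-3-ene-2,9-dione | CC(C)=CCC/C(C)=C/C[C@]12C[C@H](CC=C(C)C)C(C)(C)[C@@](C(=O)c3ccccc3)(C2=O)C(=O)C(CC=C(C)C)=C1O | intermediate
16 | homoadamantane 1,2-dioxan-3-ol: C3 bonded to the former prenyl CH, whose C(CH3)2–O–O group closes on C4 as a hemiketal; C3 prenyl intact | CC(C)=CCC/C(C)=C/C[C@]12C[C@@H]3C[C@@H]4C(C)(C)OO[C@@]1(O)[C@]4(CC=C(C)C)C(=O)[C@](C(=O)c5ccccc5)(C2=O)C3(C)C | intermediate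
17 | dioxepane hydroperoxide: the target with C(CH3)2–OOH in place of C(CH3)2–OH (not isolated) | CC(C)=CCC/C(C)=C/C[C@]12C[C@@H]3C[C@@H]4C(C)(C)OO[C@H](C(C)(C)OO)C[C@@]4(C1=O)C(=O)[C@](C(=O)c1ccccc1)(C2=O)C3(C)C | intermediate
18 | CNP0148771.1 | CC(C)=CCC/C(C)=C/C[C@]12C[C@@H]3C[C@@H]4C(C)(C)OO[C@H](C(C)(C)O)C[C@@]4(C1=O)C(=O)[C@](C(=O)c1ccccc1)(C2=O)C3(C)C | target

Total step count: 12. Longest linear sequence: 10 steps (steps 1–3, then 6–12); the arene branch (steps 4 and 5) joins at step 6.

**Steps most likely to fail**

1. Step 12. The chain may not be sustained if the hemiketal releases its hydroperoxide too slowly, and the 7-exo addition may show poor facial selectivity. Fallback with known chemistry, from 15 to 18 without resting at 16: 15 is submitted to a metal-free radical-chain aerobic cyclisation of the 2-alkyl-1,3-diketone (O2 5 atm, di-tert-butyl hyponitrite, t-BuOH, 35 °C), so that no reductant intercepts the tertiary peroxyl radical and it closes onto the C3 prenyl group within the same cascade as the C–C bond formation. PPh3 work-up of the resulting hydroperoxide 17 gives 18; this forms no compound outside the list (none, F0).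

2. Step 11. O2 may capture the C3 radical before the C–C closure, and 5-exo closures may compete (tertiary radical onto the C3 prenyl group, C3 radical onto the geranyl alkene). Fallback from 15, returning at 16, with carbon–carbon and carbon–oxygen bond formation separated: anaerobic oxidative cyclisation with Mn(OAc)3·2H2O and Cu(OAc)2·H2O in degassed AcOH, in which divalent copper oxidises the tertiary radical to the alkene, should give the isopropenyl homoadamantane F1. Isayama–Mukaiyama peroxidation of its 1,1-disubstituted alkene [Co(acac)2, O2, Et3SiH, ClCH2CH2Cl] should give the triethylsilyl peroxide F2. Desilylation with Bu4NF/AcOH frees the hydroperoxide, which closes on the C4 ketone to 16.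

3. Step 6. There is no intrinsic site selection between the geranyl- and the prenyl-bearing ring carbons in the first alkylation, so separation of two constitutional isomers may fail. Fallback from 5, returning at 12, in which only one ring carbon is alkylated when the cage is built:
 - bromination of 5 (N-bromosuccinimide, MeCN, 0 °C) gives the monobromide F3;
 - C-geranylation with 8 (aq. KOH) gives the bromo geranyl benzophenone F4;
 - the annulation of step 6 with 4 then has to start at the geranyl-bearing carbon and, provided the benzoyl-bearing carbon again serves as the Michael donor, gives the bromo adamantanol F5;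
 - retro-aldol/vinylcerium addition as in step 7 gives the 3-bromo bicyclic carbinol F6;
 - zinc in AcOH removes the bromine from the 2-bromo-1,3-diketone to give the 3-unsubstituted bicyclic carbinol F7;
 - C-prenylation with 6 (aq. KOH, 0 °C) gives 12.

Further compounds
F0 | step 12 | none | none
F1 | step 11 | isopropenyl homoadamantane (C3 bonded to the CH that carries the isopropenyl group; C3 prenyl intact) | CC(C)=CCC/C(C)=C/C[C@]12C[C@@H]3C[C@H](C(C)=C)[C@](CC=C(C)C)(C1=O)C(=O)[C@](C(=O)c4ccccc4)(C2=O)C3(C)C
F2 | step 11 | triethylsilyl peroxide of the open form of 16 | CC(C)=CCC/C(C)=C/C[C@]12C[C@@H]3C[C@H](C(C)(C)OO[Si](CC)(CC)CC)[C@](CC=C(C)C)(C1=O)C(=O)[C@](C(=O)c4ccccc4)(C2=O)C3(C)C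
F3 | step 6 | (3-bromo-2,4,6-trihydroxyphenyl)(phenyl)methanone | O=C(c1ccccc1)c1c(O)cc(O)c(Br)c1O
F4 | step 6 | {3-bromo-5-[(2E)-3,7-dimethylocta-2,6-dien-1-yl]-2,4,6-trihydroxyphenyl}(phenyl)methanone | O=C(c1ccccc1)c1c(O)c(C/C=C(\C)CCC=C(C)C)c(O)c(Br)c1O
F5 | step 6 | 3-bromo analogue of adamantanol 11 | CC(C)=CCC/C(C)=C/C[C@]12C[C@@H]3C(O)[C@](Br)(C1=O)C(=O)[C@](C(=O)c4ccccc4)(C2=O)C3(C)C
F6 | step 6 | 3-bromo analogue of 12 | CC(C)=CCC/C(C)=C/C[C@]12C[C@H](C(O)C=C)C(C)(C)[C@@](C(=O)c3ccccc3)(C2=O)C(=O)C(Br)=C1O
F7 | step 6 | 3-unsubstituted analogue of 12 | CC(C)=CCC/C(C)=C/C[C@]12C[C@H](C(O)C=C)C(C)(C)[C@@](C(=O)c3ccccc3)(C2=O)C(=O)C=C1O
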